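**Plan**

1. Numbering used throughout: quinone ring C1 (C=O next to the ring CH), C2 (OH), C3 (docosyl), C4 (C=O), C5 (OMe), C6 (H).
2. Enabling feature: the oxygens on C1 and C5 lie meta to the chain-bearing C3, the 1,3-dioxygenation pattern of a resorcinol folded from a fatty-acyl-primed tetraketide. The C2 hydroxyl and the C4 carbonyl oxygen are not part of that pattern and are added late.
3. Retrosynthesis: remove the C2–O bond (Thiele–Winter) and the C4–O bond (Teuber), restore a carboxyl on C2, cut the C2–C3 ring bond (aldol) to an open-chain 3,5,7-triketo ester, then cut the chain bond between the triketide and the C23 acyl unit (Claisen).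
4. Forward: the chain is joined in step 3 and the only ring closes in step 4. The retained ester then allows a single O-methylation before it is removed, and the two remaining oxygens are introduced.
5. Stereochemistry: the target is achiral; the two centres of the transient aldol adduct vanish on aromatisation.

Key step: step 4

Remark on the chemistry: the polyketone intermediates are drawn as keto tautomers although they should exist largely as enols, and the target is drawn as the hydrogen-bonded 2-hydroxy-1,4-quinone tautomer.

**Route**

Step 1
Reactants: 1 dehydroacetic acid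
Product: 2 methyl 3,5-dioxohexanoate
Conditions: Mg(OMe)2 (2 equiv), MeOH, reflux; then 2 M HCl
Reagents that add atoms: methanol, CO; magnesium methoxide, C[O-].C[O-].[Mg+2]
Why: Methoxide opens the pyranone lactone and the resulting 2-acetyl-3,5-dioxo ester loses its acetyl group as methyl acetate by retro-Claisen cleavage, the magnesium chelate shielding the diketo ester from further cleavage; this is a known alcoholysis–deacetylation of dehydroacetic acid.

Step 2
Reactants: 3 tricosanoic acid
Product: 4 methyl tricosanoate
Conditions: MeOH, H2SO4 (cat.), reflux
Reagents that add atoms: methanol, CO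
Why: Fischer esterification, driven to completion by the excess of methanol.

Step 3
Reactants: 2 methyl 3,5-dioxohexanoate; 4 methyl tricosanoate
Product: 5 methyl 3,5,7-trioxononacosanoate
Conditions: 2 (2.2 equiv), LiN(iPr)2 (6.8 equiv), THF, 0 °C; then 4 in THF, 0 °C to rt; then cold 2 M HCl
Reagents that add atoms: none
Why: Claisen condensation of a β-polycarbonyl polyanion, in which the trianion of 2 reacts only at its last-formed, most basic terminal carbanion (C6) and the second equivalent of trianion takes up the acidic proton of the new 1,3-diketone so that the addition is not reversed.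

Step 4
Reactants: 5 methyl 3,5,7-trioxononacosanoate
Product: 7 methyl 6-docosyl-2,4-dihydroxybenzoate, via cyclic aldol adduct 6 (not isolated)
Conditions: Cs2CO3 (1.5 equiv), MeOH–THF (1:1), rt; then HCl in MeOH, rt
Reagents that add atoms: none
Why: Carbonate deprotonates the C2 methylene, the only terminal position flanked by two carbonyls, and this stabilised carbanion adds to the C7 ketone; the β-hydroxy ketone 6 then loses water across C2–C7 on acidification and the C3 and C5 carbonyls enolise, so the ring becomes aromatic irreversibly. The closest known reaction type is the biomimetic aldol aromatisation of 3,5,7-triketo esters to β-resorcylates. The single new ring closes in a 6-(enolexo)-exo-trig mode, with C2–C7 (target C2–C3) as the new bond. No stereocentre is created in the product, since both centres of 6 are erased on dehydration. The step needs aldol closure to win over Claisen closure (C6 onto the ester, giving an acylphloroglucinol), over lactonisation to a 4-hydroxy-2-pyranone and over aldol attack from C8. The substrate secures this because C2 is far more acidic than the singly activated C8 and the C7 ketone is more electrophilic than the enolate-deactivated ester, while mild carbonate in methanol neither activates the ester as a chelating alkoxide would nor dehydrates toward the pyranone.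

Step 5
Reactants: 7 methyl 6-docosyl-2,4-dihydroxybenzoate
Product: 8 methyl 6-docosyl-2-hydroxy-4-methoxybenzoate
Conditions: MeI (1.1 equiv), K2CO3, acetone, reflux
Reagents that add atoms: iodomethane, CI
Why: Williamson etherification in which the 2-hydroxyl, hydrogen-bonded to the ester carbonyl, is much less nucleophilic, so one equivalent of iodomethane should alkylate only the 4-hydroxyl and exactly one methyl group is installed.

Step 6
Reactants: 8 methyl 6-docosyl-2-hydroxy-4-methoxybenzoate
Product: 10 3-docosyl-5-methoxyphenol, via 6-docosyl-2-hydroxy-4-methoxybenzoic acid 9 (not isolated)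
Conditions: KOH, ethylene glycol–H2O, 160 °C, N2; then 2 M HCl to pH 1, 90 °C
Reagents that add atoms: none
Why: Saponification of the hindered salicylate needs forcing conditions, after which the electron-rich acid 9 should undergo protodecarboxylation by ipso-protonation on warming in acid, as β-resorcylic acids do.

Step 7
Reactants: 10 3-docosyl-5-methoxyphenol
Product: 11 2-docosyl-6-methoxy-1,4-benzoquinone
Conditions: (KSO3)2NO (2.5 equiv), KH2PO4 (aq), methyltrioctylammonium chloride (cat.), CH2Cl2–H2O, rt
Reagents that add atoms: potassium nitrosodisulfonate (Fremy's salt), [K+].[K+].[O]N(S(=O)(=O)[O-])S(=O)(=O)[O-]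
Why: Teuber oxidation, in which one nitroxyl radical abstracts the phenolic hydrogen and a second delivers oxygen to the open para position (C4, between the chain and the methoxyl), giving the para-quinone as is usual for phenols with a free para site.

Step 8
Reactants: 11 2-docosyl-6-methoxy-1,4-benzoquinone
Product: 12 3-docosyl-5-methoxybenzene-1,2,4-triyl triacetate
Conditions: Ac2O, conc. H2SO4 (cat.), rt to 40 °C
Reagents that add atoms: acetic anhydride, CC(=O)OC(C)=O
Why: Thiele–Winter acetoxylation, in which the methoxy-substituted half of the quinone is a vinylogous ester with an electron-rich α-carbon (C6), so acetate should add in the conjugate sense to C2 of the alkyl-substituted enedione half, para to the methoxy-bearing carbon, and the resulting hydroquinone is acetylated in the same flask.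

Step 9
Reactants: 12 3-docosyl-5-methoxybenzene-1,2,4-triyl triacetate
Product: 14 3-docosyl-2-hydroxy-5-methoxy-1,4-benzoquinone, via 3-docosyl-5-methoxybenzene-1,2,4-triol 13 (not isolated)
Conditions: HCl (3 M in MeOH), N2, 65 °C; evaporate; then FeCl3 (2.2 equiv), EtOAc–H2O, rt
Reagents that add atoms: none
Why: Acid-catalysed transesterification should free the hydroxyhydroquinone 13 without touching the aryl methyl ether, and FeCl3 oxidation then gives the quinone, which settles as the 2-hydroxy-1,4-quinone tautomer with the hydroxyl hydrogen-bonded to the C1 carbonyl.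

**Compound list**

1 | dehydroacetic acid (3-acetyl-4-hydroxy-6-methyl-2H-pyran-2-one) | CC(=O)C1=C(O)C=C(C)OC1=O | starting material
2 | methyl 3,5-dioxohexanoate | CC(=O)CC(=O)CC(=O)OC | intermediate
3 | tricosanoic acid | CCCCCCCCCCCCCCCCCCCCCCC(=O)O | starting material
4 | methyl tricosanoate | CCCCCCCCCCCCCCCCCCCCCCC(=O)OC | intermediate
5 | methyl 3,5,7-trioxononacosanoate (keto form drawn) | CCCCCCCCCCCCCCCCCCCCCCC(=O)CC(=O)CC(=O)CC(=O)OC | intermediate
6 | cyclic aldol adduct, methyl 2-docosyl-2-hydroxy-4,6-dioxocyclohexane-1-carboxylate (racemic mixture of diastereomers, both centres lost on aromatisation; not isolated) | CCCCCCCCCCCCCCCCCCCCCCC1(O)CC(=O)CC(=O)C1C(=O)OC | intermediate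
7 | methyl 6-docosyl-2,4-dihydroxybenzoate | CCCCCCCCCCCCCCCCCCCCCCc1cc(O)cc(O)c1C(=O)OC | intermediate
8 | methyl 6-docosyl-2-hydroxy-4-methoxybenzoate | CCCCCCCCCCCCCCCCCCCCCCc1cc(OC)cc(O)c1C(=O)OC | intermediate
9 | 6-docosyl-2-hydroxy-4-methoxybenzoic acid (not isolated) | CCCCCCCCCCCCCCCCCCCCCCc1cc(OC)cc(O)c1C(=O)O | intermediate
10 | 3-docosyl-5-methoxyphenol | CCCCCCCCCCCCCCCCCCCCCCc1cc(O)cc(OC)c1 | intermediate
11 | 2-docosyl-6-methoxy-1,4-benzoquinone | CCCCCCCCCCCCCCCCCCCCCCC1=CC(=O)C=C(OC)C1=O | intermediate
12 | 3-docosyl-5-methoxybenzene-1,2,4-triyl triacetate | CCCCCCCCCCCCCCCCCCCCCCc1c(OC(C)=O)c(OC(C)=O)cc(OC)c1OC(C)=O | intermediate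
13 | 3-docosyl-5-methoxybenzene-1,2,4-triol (not isolated) | CCCCCCCCCCCCCCCCCCCCCCc1c(O)c(O)cc(OC)c1O | intermediate
14 | 3-docosyl-2-hydroxy-5-methoxy-1,4-benzoquinone (CNP0107063.0) | CCCCCCCCCCCCCCCCCCCCCCC1=C(O)C(=O)C=C(OC)C1=O | target

**Step count and risks**

Total step count: 9. Longest linear sequence: 8 steps (step 1 or step 2, then steps 3 to 9).

Steps most likely to fail:

Step 3 (polyanion Claisen condensation). Proton transfer from the α-methylene of the fatty ester to the terminal carbanion, together with quenching of unreacted trianion by the more acidic product, may stall the acylation. Poor solubility of the C23 ester in cold THF would add to this. The fallback sets out from 3 and rejoins the route at 5. The acid 3 would be converted with 1,1'-carbonyldiimidazole and N,O-dimethylhydroxylamine hydrochloride into N-methoxy-N-methyltricosanamide F1, whose tetrahedral adduct cannot collapse before work-up. Commercial 2,2,6-trimethyl-4H-1,3-dioxin-4-one would be acetylated at its methyl group (LiN(SiMe3)2, THF, −78 °C, then acetyl chloride) to 2,2-dimethyl-6-(2-oxopropyl)-4H-1,3-dioxin-4-one F2. The dianion of F2 (LiN(iPr)2, 2 equiv) would be acylated at its terminal methyl by F1 to give 6-(2,4-dioxohexacosyl)-2,2-dimethyl-4H-1,3-dioxin-4-one F3. Heating F3 in toluene with methanol at 110 °C should expel acetone and trap the acylketene as the triketo ester 5.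

Step 4 (aldol aromatisation). Closure in the Claisen sense or lactonisation to a pyranone may divert material, and incomplete dehydration of the aldol adduct may leave the ring non-aromatic. The fallback sets out from 4 and rejoins at 7, building the ring by the classical cyclohexanedione route so that no polyketone has to choose between closure modes. Ester 4 would be reduced with iBu2AlH (toluene–CH2Cl2, −78 °C) to tricosanal F4. Wittig olefination with 1-(triphenylphosphoranylidene)propan-2-one would give (E)-hexacos-3-en-2-one F5. Michael addition of dimethyl malonate followed by Dieckmann-type closure (NaOMe, MeOH, reflux) would give methyl 6-docosyl-2-hydroxy-4-oxocyclohex-2-ene-1-carboxylate F6 (racemic, trans). Dehydrogenation with Br2 in DMF should then deliver the resorcylate 7.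

Step 8 (Thiele–Winter acetoxylation). Conjugate addition of acetate to the hindered 2,6-disubstituted quinone may be slow, may go partly to C6, or may be accompanied by acid-induced loss of the methoxy group. The fallback sets out from 11 and rejoins at 14. Nucleophilic epoxidation of the alkyl-bearing enedione double bond of 11 (H2O2, Na2CO3, aqueous THF–MeOH) would give the racemic epoxide 1-docosyl-3-methoxy-7-oxabicyclo[4.1.0]hept-3-ene-2,5-dione F7; the vinylogous-ester double bond is too electron-rich for hydroperoxide addition. Acid-induced opening and enolisation of the epoxide (cold concentrated H2SO4) should then give the hydroxyquinone 14 directly, with the oxygen retained on C2.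

**Further compounds**

F1 | step 3 | N-methoxy-N-methyltricosanamide | CCCCCCCCCCCCCCCCCCCCCCC(=O)N(C)OC
F2 | step 3 | 2,2-dimethyl-6-(2-oxopropyl)-4H-1,3-dioxin-4-one | CC(=O)CC1=CC(=O)OC(C)(C)O1
F3 | step 3 | 6-(2,4-dioxohexacosyl)-2,2-dimethyl-4H-1,3-dioxin-4-one | CCCCCCCCCCCCCCCCCCCCCCC(=O)CC(=O)CC1=CC(=O)OC(C)(C)O1
F4 | step 4 | tricosanal | CCCCCCCCCCCCCCCCCCCCCCC=O
F5 | step 4 | (E)-hexacos-3-en-2-one | CCCCCCCCCCCCCCCCCCCCCC/C=C/C(C)=O
F6 | step 4 | methyl 6-docosyl-2-hydroxy-4-oxocyclohex-2-ene-1-carboxylate (trans, racemic; one enantiomer drawn) | CCCCCCCCCCCCCCCCCCCCCC[C@@H]1CC(=O)C=C(O)[C@H]1C(=O)OC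
F7 | step 8 | 1-docosyl-3-methoxy-7-oxabicyclo[4.1.0]hept-3-ene-2,5-dione (cis-fused epoxide, racemic; one enantiomer drawn) | CCCCCCCCCCCCCCCCCCCCCC[C@]12O[C@H]1C(=O)C=C(OC)C2=O
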